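**Plan**

- Retrosynthesis: the C13=C14 alkene is cut first (olefination of a C13 ketone), then C11–C12 and C8–C9 together (radical addition–cyclisation), then C10–vinyl, C10–CH3 and C5–C6 on a ring A derived from dimedone. Labdane numbers are used throughout.
- Enabling feature: on ring A the C10 vinyl group (C9=C11) and the C5 but-3-ynyl arm (C8≡C17) make up a 1,7-enyne. A radical that adds at C11 is relayed through C9 to C8 and leaves the exocyclic C8=C17 methylene of ring B.
- Forward order: ring A is dressed first (C5 arm by allylation and extension to the alkyne, C10 methyl by 1,2-addition with carbonyl transposition, C10 vinyl by conjugate addition, C2 methoxy by reduction and methylation). Ring B then closes while C12–C16 is joined in one radical step, and olefination plus ester cleavage complete the chain.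
- Stereochemistry: C5 from a chiral palladium catalyst; C10 from attack anti to the C5 arm; C2 from thermodynamic (equatorial) ketone reduction; C9 from the chair-like 6-exo-dig transition state.
- The C13=C14 geometry is not controlled by the reagent: the Wittig step is expected to give both isomers and the Z isomer is separated.

Key step: step 12

Assumption: one enantiomer of the ligand in step 3 is taken to give the (R) product by analogy with related allyl enol carbonates; the sense of induction is to be established on the first run.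

**Route**

Step 1
Reactants: 1 dimedone
Product: 2 3-isobutoxy-5,5-dimethylcyclohex-2-en-1-one
Conditions: i-BuOH, TsOH·H2O (cat.), toluene, reflux, azeotropic removal of water
Reagents that add atoms: 2-methylpropan-1-ol CC(C)CO
Why: Acid-catalysed enol ether formation from the enolised 1,3-dione gives the vinylogous ester, which masks the future C2 carbonyl and leaves the future C5 as the only position for kinetic enolisation.

Step 2
Reactants: 2 3-isobutoxy-5,5-dimethylcyclohex-2-en-1-one
Product: 3 allyl (5-isobutoxy-3,3-dimethylcyclohexa-1,5-dien-1-yl) carbonate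
Conditions: LiN(i-Pr)2, TMEDA, THF, −78 °C; then allyl chloroformate, −78 °C
Reagents that add atoms: allyl chloroformate C=CCOC(Cl)=O
Why: Kinetic deprotonation of a vinylogous ester takes place at the alpha-prime carbon (future C5), and the hard chloroformate acylates this hindered enolate on oxygen (enol carbonate formation).

Step 3
Reactants: 3 allyl (5-isobutoxy-3,3-dimethylcyclohexa-1,5-dien-1-yl) carbonate
Product: 4 (R)-6-allyl-3-isobutoxy-5,5-dimethylcyclohex-2-en-1-one
Conditions: Pd2(dba)3·CHCl3 (2.5 mol %), trans-N,N'-bis[2-(diphenylphosphino)benzoyl]cyclohexane-1,2-diamine (5.5 mol %, used as whichever enantiomer delivers 4), 1,4-dioxane, rt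
Reagents that add atoms: none
Why: Decarboxylative asymmetric allylic alkylation (Tsuji–Trost type): zerovalent palladium ionises the allyl carbonate, CO2 is lost, and the chiral diphosphine decides which face of the enolate carbon is allylated, which sets C5 as (R) under base-free conditions that do not equilibrate the new tertiary centre.

Step 4
Reactants: 4 (R)-6-allyl-3-isobutoxy-5,5-dimethylcyclohex-2-en-1-one
Product: 5 (R)-6-(3-hydroxypropyl)-3-isobutoxy-5,5-dimethylcyclohex-2-en-1-one
Conditions: 9-BBN, THF, 0 °C → rt; then aq. NaOAc, H2O2, 0 °C → rt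
Reagents that add atoms: hydrogen peroxide OO
Why: Anti-Markovnikov hydroboration–oxidation of the terminal alkene, which 9-BBN should take far faster than the deactivated vinylogous ester carbonyl or the push–pull enol ether alkene.

Step 5
Reactants: 5 (R)-6-(3-hydroxypropyl)-3-isobutoxy-5,5-dimethylcyclohex-2-en-1-one
Product: 6 3-[(1R)-4-isobutoxy-6,6-dimethyl-2-oxocyclohex-3-en-1-yl]propanal
Conditions: 1,1,1-triacetoxy-1,1-dihydro-1,2-benziodoxol-3(1H)-one (DMP), CH2Cl2, rt
Reagents that add atoms: none
Why: Hypervalent-iodine oxidation of the primary alcohol to the aldehyde under near-neutral conditions that leave the enol ether and the C5 centre untouched.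

Step 6
Reactants: 6 3-[(1R)-4-isobutoxy-6,6-dimethyl-2-oxocyclohex-3-en-1-yl]propanal
Product: 7 (R)-6-(but-3-yn-1-yl)-3-isobutoxy-5,5-dimethylcyclohex-2-en-1-one
Conditions: dimethyl (1-diazo-2-oxopropyl)phosphonate, K2CO3, MeOH, 0 °C → rt
Reagents that add atoms: dimethyl (1-diazo-2-oxopropyl)phosphonate CC(=O)C(=[N+]=[N-])P(=O)(OC)OC
Why: Seyferth–Gilbert homologation in its carbonate/methanol variant turns the aldehyde into the terminal alkyne C8≡C17 through a diazoalkene and alkylidene carbene, with a base too weak to epimerise C5.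

Step 7
Reactants: 7 (R)-6-(but-3-yn-1-yl)-3-isobutoxy-5,5-dimethylcyclohex-2-en-1-one
Product: 9 (R)-3,5,5-trimethyl-4-[4-(trimethylsilyl)but-3-yn-1-yl]cyclohex-2-en-1-one, via bis-silylated carbinol 8 (not isolated)
Conditions: MeLi (2.5 equiv), THF, −78 → 0 °C; Me3SiCl, 0 °C → rt; then 1 M HCl, THF, rt
Reagents that add atoms: methyllithium [Li]C; chlorotrimethylsilane C[Si](C)(C)Cl; water O
Why: Stork–Danheiser sequence: MeLi deprotonates the alkyne and adds 1,2 to the vinylogous ester carbonyl (C10 methyl), the acetylide is capped on carbon by silicon, and acid hydrolysis of the enol ether with loss of the tertiary oxygen transposes the carbonyl to C2 and places the alkene at C1=C10.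

Step 8
Reactants: 9 (R)-3,5,5-trimethyl-4-[4-(trimethylsilyl)but-3-yn-1-yl]cyclohex-2-en-1-one
Product: 11 (3S,4R)-3-ethenyl-3,5,5-trimethyl-4-[4-(trimethylsilyl)but-3-yn-1-yl]cyclohexan-1-one, via silyl enol ether 10 (not isolated)
Conditions: CH2=CHMgBr, CuBr·SMe2 (20 mol %), Me3SiCl, HMPA, THF, −78 → −40 °C; then 1 M HCl, 0 °C
Reagents that add atoms: vinylmagnesium bromide C=C[Mg]Br
Why: Chlorosilane-accelerated copper-catalysed conjugate addition: the C5 arm sits pseudo-axial to avoid the C10 methyl and the C4 methyls, so the vinyl copper reagent attacks C10 axially on the opposite face and the vinyl group ends up trans to the C5 arm (C10 quaternary centre, S in 11).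

Step 9
Reactants: 11 (3S,4R)-3-ethenyl-3,5,5-trimethyl-4-[4-(trimethylsilyl)but-3-yn-1-yl]cyclohexan-1-one
Product: 12 (1R,3S,4R)-3-ethenyl-3,5,5-trimethyl-4-[4-(trimethylsilyl)but-3-yn-1-yl]cyclohexan-1-ol
Conditions: SmI2, Et3N, H2O, THF, rt
Reagents that add atoms: none
Why: Single-electron (dissolving-metal type) ketone reduction, in which the ketyl-derived carbanion is protonated to the thermodynamically preferred equatorial alcohol because the axial epimer is penalised by the two syn-axial methyls on C4 and C10; hydride reagents would approach from the open equatorial side and give the axial alcohol instead.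

Step 10
Reactants: 12 (1R,3S,4R)-3-ethenyl-3,5,5-trimethyl-4-[4-(trimethylsilyl)but-3-yn-1-yl]cyclohexan-1-ol
Product: 14 (1S,2R,5R)-2-(but-3-yn-1-yl)-1-ethenyl-5-methoxy-1,3,3-trimethylcyclohexane, via silylalkyne methyl ether 13 (not isolated)
Conditions: NaH, MeI, THF/DMF, 0 °C → rt; then MeOH, K2CO3, rt
Reagents that add atoms: iodomethane CI
Why: Williamson methylation of the unhindered equatorial alkoxide, followed in the same flask by methoxide cleavage of the alkynyl C–Si bond, which frees the terminal alkyne without touching any stereocentre.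

Step 11
Reactants: 15 1-acetoxy-3-chloroacetone
Product: 16 1-acetoxy-3-iodopropan-2-one
Conditions: NaI, acetone, rt, dark
Reagents that add atoms: sodium iodide [Na+].[I-]
Why: Finkelstein halide exchange, driven by precipitation of NaCl, supplies the weak C–I bond needed for radical generation; the iodide is used freshly prepared.

Step 12
Reactants: 14 (1S,2R,5R)-2-(but-3-yn-1-yl)-1-ethenyl-5-methoxy-1,3,3-trimethylcyclohexane; 16 1-acetoxy-3-iodopropan-2-one
Product: 18 4-[(1R,4aR,7R,8aR)-7-methoxy-5,5,8a-trimethyl-2-methylidenedecahydronaphthalen-1-yl]-2-oxobutyl acetate (16-acetoxy-2-methoxy-14,15-dinor-ent-labd-8(17)-en-13-one), via C9 iodide adduct 17 (not isolated)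
Conditions: 16 (1.5 equiv), Et3B (0.3 equiv), air, benzene, rt; then dilution to 0.01 M, Bu3SnH (syringe pump), AIBN, 80 °C
Reagents that add atoms: none
Why: Et3B and air generate the electrophilic 3-acetoxy-2-oxopropyl radical from 16, which adds to the open terminal carbon C11 of the vinyl group, and the C9 radical is trapped by iodine transfer from 16 to give 17 (Kharasch-type atom-transfer addition). Slow addition of Bu3SnH then regenerates the C9 radical at low hydride concentration, so that attack on C8 of the tethered alkyne can outrun hydrogen transfer; the C17 vinyl radical is reduced by the stannane directly or after 1,5-hydrogen transfer from C12, and both paths end in 18. The closest known reaction type is the two-component radical addition–cyclisation of 1,6- and 1,7-enynes with α-halo carbonyl compounds under atom-transfer or tin hydride conditions. Ring B closes 6-exo-dig through a chair-like transition state on the ring A chair that holds the C10 and C5 arms trans-diequatorial, which fixes the trans ring fusion. C9 is set in that chair by the C11 chain taking the pseudo-equatorial position beside the small C10 methyl and away from the axial hydrogens on C5 and C7, which should give 9R (H9 anti to the C10 methyl). The step needs addition to the alkene in preference to the alkyne and cyclisation before reduction; the polarity match of the keto radical with the alkene, the quaternary C10 that leaves only C11 open, the preorganised arms and the syringe-pump regime are meant to secure these.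

Step 13
Reactants: 18 4-[(1R,4aR,7R,8aR)-7-methoxy-5,5,8a-trimethyl-2-methylidenedecahydronaphthalen-1-yl]-2-oxobutyl acetate
Product: 19 2-(trimethylsilyl)ethyl (2Z)-3-(acetoxymethyl)-5-[(1R,4aR,7R,8aR)-7-methoxy-5,5,8a-trimethyl-2-methylidenedecahydronaphthalen-1-yl]pent-2-enoate
Conditions: Ph3P=C=C=O, Me3SiCH2CH2OH, toluene, 60 °C; then 18, 90 °C; chromatographic separation of the geometrical isomers
Reagents that add atoms: (triphenylphosphoranylidene)ketene O=C=C=P(c1ccccc1)(c1ccccc1)c1ccccc1; 2-(trimethylsilyl)ethanol C[Si](C)(C)CCO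
Why: Wittig olefination with a stabilised ester ylide made in the flask from the ketenylidene phosphorane and the silyl alcohol, the α-acetoxy group activating the C13 ketone under neutral conditions that spare the acetate; since the two arms on C13 are of similar size, the Z isomer (ester cis to C16) is expected together with the E isomer and is to be separated and assigned by NOE between H14 and the C12 methylene.

Step 14
Reactants: 19 2-(trimethylsilyl)ethyl (2Z)-3-(acetoxymethyl)-5-[(1R,4aR,7R,8aR)-7-methoxy-5,5,8a-trimethyl-2-methylidenedecahydronaphthalen-1-yl]pent-2-enoate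
Product: 20 (2Z)-3-(acetoxymethyl)-5-[(1R,4aR,7R,8aR)-7-methoxy-5,5,8a-trimethyl-2-methylidenedecahydronaphthalen-1-yl]pent-2-enoic acid (16-acetoxy-2-methoxy-ent-labda-8(17),13Z-dien-15-oic acid)
Conditions: Bu4NF, AcOH, THF, 0 °C → rt; aqueous citric acid work-up
Reagents that add atoms: none
Why: Fluoride attacks silicon and the β-silylethyl ester fragments to ethene, fluorotrimethylsilane and the carboxylate, while the acetic acid buffer and short contact time are chosen so that the C16 acetate is neither cleaved nor displaced by the neighbouring carboxylate and the alkene geometry is kept.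

**Compound list**

1 | dimedone (5,5-dimethylcyclohexane-1,3-dione) | CC1(C)CC(=O)CC(=O)C1 | starting material
2 | 3-isobutoxy-5,5-dimethylcyclohex-2-en-1-one | CC(C)COC1=CC(=O)CC(C)(C)C1 | intermediate
3 | allyl (5-isobutoxy-3,3-dimethylcyclohexa-1,5-dien-1-yl) carbonate | C=CCOC(=O)OC1=CC(C)(C)CC(OCC(C)C)=C1 | intermediate
4 | (R)-6-allyl-3-isobutoxy-5,5-dimethylcyclohex-2-en-1-one | C=CC[C@@H]1C(C)(C)CC(OCC(C)C)=CC1=O | intermediate
5 | (R)-6-(3-hydroxypropyl)-3-isobutoxy-5,5-dimethylcyclohex-2-en-1-one | OCCC[C@@H]1C(C)(C)CC(OCC(C)C)=CC1=O | intermediate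
6 | 3-[(1R)-4-isobutoxy-6,6-dimethyl-2-oxocyclohex-3-en-1-yl]propanal | O=CCC[C@@H]1C(C)(C)CC(OCC(C)C)=CC1=O | intermediate
7 | (R)-6-(but-3-yn-1-yl)-3-isobutoxy-5,5-dimethylcyclohex-2-en-1-one | C#CCC[C@@H]1C(C)(C)CC(OCC(C)C)=CC1=O | intermediate
8 | bis-silylated carbinol: {[(6R)-3-isobutoxy-1,5,5-trimethyl-6-[4-(trimethylsilyl)but-3-yn-1-yl]cyclohex-2-en-1-yl]oxy}trimethylsilane, both C1 epimers (formed in the flask) | C[Si](C)(C)C#CCC[C@@H]1C(C)(C)CC(OCC(C)C)=CC1(C)O[Si](C)(C)C | intermediate
9 | (R)-3,5,5-trimethyl-4-[4-(trimethylsilyl)but-3-yn-1-yl]cyclohex-2-en-1-one | C[Si](C)(C)C#CCC[C@@H]1C(C)(C)CC(=O)C=C1C | intermediate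
10 | silyl enol ether of 11: trimethylsilyl ether of the C2-enol (C1=C2), C5 and C10 configured as in 11 (formed in the flask) | C[Si](C)(C)C#CCC[C@@H]1C(C)(C)CC(O[Si](C)(C)C)=C[C@@]1(C)C=C | intermediate
11 | (3S,4R)-3-ethenyl-3,5,5-trimethyl-4-[4-(trimethylsilyl)but-3-yn-1-yl]cyclohexan-1-one | C[Si](C)(C)C#CCC[C@@H]1C(C)(C)CC(=O)C[C@@]1(C)C=C | intermediate
12 | (1R,3S,4R)-3-ethenyl-3,5,5-trimethyl-4-[4-(trimethylsilyl)but-3-yn-1-yl]cyclohexan-1-ol (equatorial alcohol) | C[Si](C)(C)C#CCC[C@@H]1C(C)(C)C[C@@H](O)C[C@@]1(C)C=C | intermediate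
13 | silylalkyne methyl ether: {4-[(1R,2S,4R)-2-ethenyl-4-methoxy-2,6,6-trimethylcyclohexyl]but-1-yn-1-yl}trimethylsilane (formed in the flask) | C[Si](C)(C)C#CCC[C@@H]1C(C)(C)C[C@@H](OC)C[C@@]1(C)C=C | intermediate
14 | (1S,2R,5R)-2-(but-3-yn-1-yl)-1-ethenyl-5-methoxy-1,3,3-trimethylcyclohexane (ring A enyne) | C#CCC[C@@H]1C(C)(C)C[C@@H](OC)C[C@@]1(C)C=C | intermediate
15 | 1-acetoxy-3-chloroacetone (3-chloro-2-oxopropyl acetate) | CC(=O)OCC(=O)CCl | starting material
16 | 1-acetoxy-3-iodopropan-2-one | CC(=O)OCC(=O)CI | intermediate
17 | C9 iodide adduct: 5-[(1R,2R,5R)-2-(but-3-yn-1-yl)-5-methoxy-1,3,3-trimethylcyclohexyl]-5-iodo-2-oxopentyl acetate, both epimers at the iodine-bearing carbon, ring configured as in 14 (formed in the flask) | C#CCC[C@@H]1C(C)(C)C[C@@H](OC)C[C@@]1(C)C(I)CCC(=O)COC(C)=O | intermediate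
18 | 4-[(1R,4aR,7R,8aR)-7-methoxy-5,5,8a-trimethyl-2-methylidenedecahydronaphthalen-1-yl]-2-oxobutyl acetate (16-acetoxy-2-methoxy-14,15-dinor-ent-labd-8(17)-en-13-one) | C=C1CC[C@@H]2C(C)(C)C[C@@H](OC)C[C@@]2(C)[C@@H]1CCC(=O)COC(C)=O | intermediate
19 | 2-(trimethylsilyl)ethyl (2Z)-3-(acetoxymethyl)-5-[(1R,4aR,7R,8aR)-7-methoxy-5,5,8a-trimethyl-2-methylidenedecahydronaphthalen-1-yl]pent-2-enoate | C=C1CC[C@@H]2C(C)(C)C[C@@H](OC)C[C@@]2(C)[C@@H]1CC/C(=C/C(=O)OCC[Si](C)(C)C)COC(C)=O | intermediate
20 | (2Z)-3-(acetoxymethyl)-5-[(1R,4aR,7R,8aR)-7-methoxy-5,5,8a-trimethyl-2-methylidenedecahydronaphthalen-1-yl]pent-2-enoic acid | C=C1CC[C@@H]2C(C)(C)C[C@@H](OC)C[C@@]2(C)[C@@H]1CC/C(=C/C(=O)O)COC(C)=O | target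

**Step count and risks**

Total step count: 14. Longest linear sequence: 13 steps (steps 1–10 and 12–14); step 11 is a one-step side branch.

Steps most likely to fail:

1. Step 12. What may go wrong: hydrogen transfer from the stannane to the open-chain C9 radical outruns the 6-exo-dig closure, so the chain ends at the uncyclised adduct; part of the closure may also pass through the chair with the C11 chain pseudo-axial and give the C9 epimer. The fallback answers the first process only; the C9 epimer would have to be removed by chromatography at 18 or 19. The fallback replaces iodine transfer and stannane by degenerative xanthate transfer, sets out from 14 and 15 and comes back to the route at 18. KSC(S)OEt in acetone converts 15 into the xanthate S-(3-acetoxy-2-oxopropyl) O-ethyl dithiocarbonate F1. Catalytic dilauroyl peroxide in refluxing 1,2-dichloroethane adds F1 across the vinyl group of 14 to give the C9 xanthate adduct, 5-[2-(but-3-yn-1-yl)-5-methoxy-1,3,3-trimethylcyclohexyl]-5-[(ethoxycarbonothioyl)sulfanyl]-2-oxopentyl acetate F2. Portionwise stoichiometric dilauroyl peroxide in refluxing 2-propanol/1,2-dichloroethane then regenerates the C9 radical with no fast hydrogen donor present, so ring closure should precede reduction, and the vinyl radical is quenched by the solvent to give 18.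

2. Step 13. What may go wrong: the oxaphosphetane forms with the ester on the C12 side, so the E isomer predominates and little of the Z ester is obtained. The fallback locks the geometry in a ring, sets out from 18 and comes back to the route at 20. K2CO3 in MeOH removes the acetate to give the hydroxy ketone 16-hydroxy-2-methoxy-14,15-dinor-ent-labd-8(17)-en-13-one F3. Ph3P=C=C=O in refluxing toluene acylates the hydroxyl and closes by intramolecular Wittig reaction to the butenolide 2-methoxy-ent-labda-8(17),13-dien-15,16-olide F4, in which C15 and C16 are necessarily cis. LiOH in THF/H2O opens the lactone to the lithium hydroxy carboxylate, which is alkylated on the carboxylate with 2-(trimethylsilyl)ethoxymethyl chloride in DMF to 2-(trimethylsilyl)ethoxymethyl (13Z)-16-hydroxy-2-methoxy-ent-labda-8(17),13-dien-15-oate F5. This is acetylated at once (Ac2O, pyridine, DMAP, 0 °C) to 2-(trimethylsilyl)ethoxymethyl (13Z)-16-acetoxy-2-methoxy-ent-labda-8(17),13-dien-15-oate F6 before it can relactonise. MgBr2·OEt2 in CH2Cl2 then cleaves the acetal ester to 20.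

3. Step 3. What may go wrong: poor facial discrimination at the enolate carbon because it is flanked by the quaternary C4, so 4 is formed with low enantiomeric purity. The fallback replaces catalyst control by resolution, sets out from 2 and comes back to the route at 4. Deprotonation of 2 with LiN(i-Pr)2 and alkylation with allyl bromide (Stork–Danheiser alkylation) gives racemic 6-allyl-3-isobutoxy-5,5-dimethylcyclohex-2-en-1-one F7, which is separated by preparative chromatography on a chiral stationary phase; the (R) enantiomer is 4.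

Further compounds
F1 | step 12 | S-(3-acetoxy-2-oxopropyl) O-ethyl dithiocarbonate | CCOC(=S)SCC(=O)COC(C)=O
F2 | step 12 | 5-[2-(but-3-yn-1-yl)-5-methoxy-1,3,3-trimethylcyclohexyl]-5-[(ethoxycarbonothioyl)sulfanyl]-2-oxopentyl acetate (ring configured as in 14, both epimers at the sulfur-bearing carbon) | C#CCC[C@@H]1C(C)(C)C[C@@H](OC)C[C@@]1(C)C(SC(=S)OCC)CCC(=O)COC(C)=O
F3 | step 13 | 16-hydroxy-2-methoxy-14,15-dinor-ent-labd-8(17)-en-13-one | C=C1CC[C@@H]2C(C)(C)C[C@@H](OC)C[C@@]2(C)[C@@H]1CCC(=O)CO
F4 | step 13 | 2-methoxy-ent-labda-8(17),13-dien-15,16-olide | C=C1CC[C@@H]2C(C)(C)C[C@@H](OC)C[C@@]2(C)[C@@H]1CCC1=CC(=O)OC1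
F5 | step 13 | 2-(trimethylsilyl)ethoxymethyl (13Z)-16-hydroxy-2-methoxy-ent-labda-8(17),13-dien-15-oate | C=C1CC[C@@H]2C(C)(C)C[C@@H](OC)C[C@@]2(C)[C@@H]1CC/C(=C/C(=O)OCOCC[Si](C)(C)C)CO
F6 | step 13 | 2-(trimethylsilyl)ethoxymethyl (13Z)-16-acetoxy-2-methoxy-ent-labda-8(17),13-dien-15-oate | C=C1CC[C@@H]2C(C)(C)C[C@@H](OC)C[C@@]2(C)[C@@H]1CC/C(=C/C(=O)OCOCC[Si](C)(C)C)COC(C)=O
F7 | step 3 | racemic 6-allyl-3-isobutoxy-5,5-dimethylcyclohex-2-en-1-one | C=CCC1C(C)(C)CC(OCC(C)C)=CC1=O
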